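Time comes first, because the questions stand at 1.5 min, 50 min and 30 h, while the earliest reading of either run comes at 2.00 h, later than the middle time.

| flask | substrate | reagent | catalyst | remark | time |
|---|---|---|---|---|---|
| alder | 6 mM | 10.8 mM | 24 µM | run made earlier |  |
| birch | 24 mM | 10.8 mM | 24 µM | run made earlier |  |
| flask | 12 mM | 10.8 mM | 24 µM |  | 30 h |

- alder (time / h: isomer of the product A / %, target / %): 5.00: 29.5, 10.1; 10.0: 28.6, 10.6; 15.0: 28.6, 9.9; 20.0: 28.7, 10.7; 25.0: 28.9, 10.9
- birch (time / h: isomer of the product A / %, target / %): 2.00: 14.4, 5.9; 4.00: 14.8, 4.7; 6.00: 15.4, 5.4; 12.0: 14.9, 5.1; 25.0: 15.1, 4.3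

(readings scatter by 0.5 percentage points)

* ratio of isomer of the product A to target at 1.5 min
* ratio of isomer of the product A to target at 50 min
* ratio of isomer of the product A to target at 30 h
* which of isomer of the product A and target there is more of at 30 h

Both runs look flat, so we replace each curve by its mean, as fractions of the substrate charged. Alder averages 28.9 % isomer of the product A and 10.4 % target. Birch averages 14.9 % and 5.08 %. The fractions differ widely, but their quotients do not: 2.76 and 2.94.

What does the mean cost? Taking the error of mean target, the quotients carry about 0.0592 and 0.129, and their gap of 0.173 is less than the sum of these. So the difference may be scatter.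

We therefore carry the plateau ratio, the mean of the two quotients, 2.85. The flask's substrate lies between the two charges, so we expect this ratio at 30 h, with more isomer of the product A than target. For the two early times we commit to no number.

The forecast gave 2.9, 2.9 and 2.9, with isomer of the product A ahead, adding “If the plateau is equilibrium, the kinetic ratio could differ”.

    substrate + reagent ⇌ target (K = 69.0 M⁻¹, k = 1.10 M⁻¹ min⁻¹)
    substrate + reagent ⇌ isomer of the product A (K = 190 M⁻¹, k = 0.390 M⁻¹ min⁻¹)
    target + catalyst ⇌ isomer of the product A + catalyst, rate k3*[catalyst]*[target] forward; the back reaction follows from the equilibrium constant (k = 380 M⁻¹ min⁻¹)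
    target ⇌ isomer of the product B (K = 3.50, k = 0.0390 min⁻¹)

The flask's ratio was 0.377 at 1.5 min and 1.37 at 50 min: target led under kinetic control while substrate and reagent were turning over, and the two products stood level at 0.553 h. At 30 h the flask's ratio read 2.75, less than 0.129 below the plateau ratio. With 18 mM of reagent, isomer of the product A reached 30.6 %, and the ratio was again less than 0.129 below the plateau ratio, at 2.75.

(The runs are simulated for substances that don't exist.)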